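**Retrosynthetic overview**
- C–S last: the thioacetate comes from a primary alcohol by Mitsunobu displacement.
- Ring–CH2/CH=C bond: Pd coupling of a 6-(chloromethyl)pyranone with an (E)-alkenylalane made in the flask from 10-undecyn-1-ol; this sets the E-alkene.
- Both methoxy groups are installed by C–O bond formation on a simple 4-hydroxy-2-pyranone: C3–H methoxylation (key step, new), then carbonyl-O-methylation that turns the 2-pyranone into the 2-methoxy-4-pyranone.
- Only one ring: the pyranone is closed first, by lactonisation (C–O) of a 3,5-diketo ester from methyl 3-oxopentanoate and an acetyl donor.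

Assumptions: the target has no stereocentre, so "single enantiomer" is taken to mean the single E-alkene isomer. Simple deprotonated forms (enolates, alkoxides) are treated as forms of their parent compounds and are not numbered.

**Step 1**
Reactants: 1 methyl 3-oxopentanoate; 2 N-methoxy-N-methylacetamide
Product: 4 4-hydroxy-5,6-dimethyl-2H-pyran-2-one, via methyl 4-methyl-3,5-dioxohexanoate 3 (not isolated)
Conditions: LDA (2.2 equiv), THF, −78 → 0 °C; 2, −78 → 0 °C; aq. HCl work-up; crude 3: DBU, PhMe, 60 °C; HCl
Reagents that add atoms: none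
Why: The β-keto ester dianion is acylated at its γ-carbon by the Weinreb amide (stable tetrahedral adduct, no over-addition), and DBU then closes the ring by enol-O lactonisation (dianion Claisen acylation / lactonisation).

**Step 2**
Reactants: 4 4-hydroxy-5,6-dimethyl-2H-pyran-2-one
Product: 6 4-hydroxy-3-methoxy-5,6-dimethyl-2H-pyran-2-one, via 5,6-dimethyl-2-oxo-3-(phenyliodonio)-2H-pyran-4-olate 5 (not isolated)
Conditions: PhIO (1.0 equiv), MeOH, 3 Å MS, 0 °C → rt; then Rh2(OAc)4 (2 mol%), 40 °C
Reagents that add atoms: methanol, CO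
Why: Proposed new method: one-flask C3–H methoxylation in which PhIO (as PhI(OMe)2 in MeOH) condenses with the acidic C3–H of the cyclic 1,3-dicarbonyl to give the stabilised iodonium ylide, Rh(II) then expels PhI to form an electrophilic C3 carbenoid that inserts into the O–H of solvent methanol (oxonium ylide, 1,2-H shift), forming the C3–OMe bond; using PhIO rather than PhI(OAc)2 avoids competing insertion into acetic acid; the closest known reaction type is Rh(II)-catalysed O–H insertion of cyclic 2-diazo-1,3-dicarbonyls and carbenoid transfer from iodonium ylides of 4-hydroxycoumarins.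

**Step 3**
Reactants: 6 4-hydroxy-3-methoxy-5,6-dimethyl-2H-pyran-2-one
Product: 7 2,3-dimethoxy-5,6-dimethyl-4H-pyran-4-one
Conditions: MeOTf (1.5 equiv), CH2Cl2, rt; aq. NaHCO3
Reagents that add atoms: methyl triflate, COS(=O)(=O)C(F)(F)F
Why: In the neutral 4-hydroxy-2-pyranone the lactone carbonyl oxygen is the most nucleophilic site, so the hard methylating agent gives a 4-hydroxy-2-methoxypyrylium ion that loses a proton to the 2-methoxy-4-pyranone (regioselective O-methylation with a hard alkylating agent).

**Step 4**
Reactants: 7 2,3-dimethoxy-5,6-dimethyl-4H-pyran-4-one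
Product: 8 6-(chloromethyl)-2,3-dimethoxy-5-methyl-4H-pyran-4-one
Conditions: LiHMDS (1.1 equiv), THF, −78 °C; cannulate into C2Cl6 (1.5 equiv), THF, −78 °C
Reagents that add atoms: hexachloroethane, ClC(Cl)(Cl)C(Cl)(Cl)Cl
Why: Only the 6-methyl is vinylogous to the carbonyl, so lateral deprotonation gives the extended enolate, which takes Cl+ at the exocyclic carbon and restores the pyranone; inverse addition suppresses self-alkylation (lateral lithiation / electrophilic chlorination, as for 6-methyl-dioxinones).

**Step 5**
Reactants: 9 10-undecyn-1-ol; 8 6-(chloromethyl)-2,3-dimethoxy-5-methyl-4H-pyran-4-one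
Product: 11 6-[(2E)-12-hydroxy-3-methyldodec-2-en-1-yl]-2,3-dimethoxy-5-methyl-4H-pyran-4-one, via E-alkenyldimethylalane 10 (not isolated)
Conditions: 9 (1.3 equiv), Me3Al (3 equiv), Cp2ZrCl2 (0.25 equiv), CH2Cl2, 0 °C → rt; remove excess Me3Al in vacuo; 8 (1.0 equiv), Pd(PPh3)4 (5 mol%), THF, rt; dil. HCl
Reagents that add atoms: trimethylaluminium, C[Al](C)C
Why: Zr-catalysed syn-carboalumination puts Me on the internal and Al on the terminal alkyne carbon (Me and Al cis), and Pd-catalysed coupling of the alkenylalane with the heterobenzylic chloride proceeds with retention, so the ring CH2 ends up trans to the long chain (Negishi carboalumination / Negishi cross-coupling).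

**Step 6**
Reactants: 11 6-[(2E)-12-hydroxy-3-methyldodec-2-en-1-yl]-2,3-dimethoxy-5-methyl-4H-pyran-4-one
Product: 12 lehualide C, S-[(10E)-12-(5,6-dimethoxy-3-methyl-4-oxo-4H-pyran-2-yl)-10-methyldodec-10-en-1-yl] ethanethioate
Conditions: PPh3, DIAD, AcSH, THF, 0 °C → rt
Reagents that add atoms: thioacetic acid, CC(=O)S
Why: Mitsunobu activation of the primary alcohol and SN2 displacement by thioacetate installs the thioester under neutral conditions that leave the alkene geometry and the methoxypyranone untouched (Mitsunobu thioesterification).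

**Compound list**
1 | methyl 3-oxopentanoate | CCC(=O)CC(=O)OC | starting material
2 | N-methoxy-N-methylacetamide | CC(=O)N(C)OC | starting material
3 | methyl 4-methyl-3,5-dioxohexanoate (racemic, enolisable centre) | COC(=O)CC(=O)C(C)C(C)=O | intermediate
4 | 4-hydroxy-5,6-dimethyl-2H-pyran-2-one | Cc1oc(=O)cc(O)c1C | intermediate
5 | 5,6-dimethyl-2-oxo-3-(phenyliodonio)-2H-pyran-4-olate (iodonium ylide) | CC1=C(C)C([O-])=C([I+]c2ccccc2)C(=O)O1 | intermediate
6 | 4-hydroxy-3-methoxy-5,6-dimethyl-2H-pyran-2-one | COc1c(O)c(C)c(C)oc1=O | intermediate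
7 | 2,3-dimethoxy-5,6-dimethyl-4H-pyran-4-one | COc1oc(C)c(C)c(=O)c1OC | intermediate
8 | 6-(chloromethyl)-2,3-dimethoxy-5-methyl-4H-pyran-4-one | COc1oc(CCl)c(C)c(=O)c1OC | intermediate
9 | 10-undecyn-1-ol | C#CCCCCCCCCCO | starting material
10 | dimethyl[(1E)-11-(dimethylaluminooxy)-2-methylundec-1-en-1-yl]alane | C[Al](C)/C=C(\C)CCCCCCCCCO[Al](C)C | intermediate
11 | 6-[(2E)-12-hydroxy-3-methyldodec-2-en-1-yl]-2,3-dimethoxy-5-methyl-4H-pyran-4-one | COc1oc(C/C=C(\C)CCCCCCCCCO)c(C)c(=O)c1OC | intermediate
12 | lehualide C | COc1oc(C/C=C(\C)CCCCCCCCCSC(C)=O)c(C)c(=O)c1OC | target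

**Totals**
Total step count: 6. Longest linear sequence: 6 steps (1 → 4 → 6 → 7 → 8 → 11 → 12); alkyne 9 is commercial and enters at step 5.

**Three steps most likely to fail**

Step 2 (proposed new C–H methoxylation). Risks are Wolff-type ring contraction of the carbenoid, insertion into adventitious water, or over-oxidation. The fallback uses known chemistry and installs the C3 methoxy group before the ring is made. It sets out from 1: diazo transfer (p-ABSA, Et3N, MeCN) gives methyl 2-diazo-3-oxopentanoate F1. Rh2(OAc)4-catalysed O–H insertion into methanol gives methyl 2-methoxy-3-oxopentanoate F2. Its dianion (LDA, 2.2 equiv) is acylated with 2 to give methyl 2-methoxy-4-methyl-3,5-dioxohexanoate F3. DBU lactonisation of F3 returns to the route at 6.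

Step 4 (lateral chlorination). Risks are self-alkylation of the enolate by the product and over-chlorination. The fallback changes to an oxidation/reduction/substitution sequence and sets out from 7. SeO2 in refluxing dioxane oxidises the activated 6-methyl to 5,6-dimethoxy-3-methyl-4-oxo-4H-pyran-2-carbaldehyde F4. NaBH4 in MeOH at 0 °C gives 6-(hydroxymethyl)-2,3-dimethoxy-5-methyl-4H-pyran-4-one F5. MsCl/Et3N gives (5,6-dimethoxy-3-methyl-4-oxo-4H-pyran-2-yl)methyl methanesulfonate F6, and LiCl in DMF displaces the mesylate to come back at 8.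

Step 5 (carboalumination / coupling in one flask). Risks are attack of residual aluminium methyl species on the 2-methoxypyranone and sluggish transmetalation in the presence of the aluminium alkoxide. The fallback separates the two events and couples under neutral conditions; it sets out from 9 and uses 8. The same carboalumination is quenched with I2 to give (10E)-11-iodo-10-methylundec-10-en-1-ol F7. Pd(PPh3)4 with hexabutylditin converts it to tributyl[(1E)-11-hydroxy-2-methylundec-1-en-1-yl]stannane F8. Stille coupling of F8 with 8 (Pd2(dba)3, AsPh3, THF/NMP, 60 °C) comes back at 11.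

**Further compounds**
F1 | step 2 | methyl 2-diazo-3-oxopentanoate | CCC(=O)C(=[N+]=[N-])C(=O)OC
F2 | step 2 | methyl 2-methoxy-3-oxopentanoate (racemic) | CCC(=O)C(OC)C(=O)OC
F3 | step 2 | methyl 2-methoxy-4-methyl-3,5-dioxohexanoate (diastereomer mixture) | COC(=O)C(OC)C(=O)C(C)C(C)=O
F4 | step 4 | 5,6-dimethoxy-3-methyl-4-oxo-4H-pyran-2-carbaldehyde | COc1oc(C=O)c(C)c(=O)c1OC
F5 | step 4 | 6-(hydroxymethyl)-2,3-dimethoxy-5-methyl-4H-pyran-4-one | COc1oc(CO)c(C)c(=O)c1OC
F6 | step 4 | (5,6-dimethoxy-3-methyl-4-oxo-4H-pyran-2-yl)methyl methanesulfonate | COc1oc(COS(C)(=O)=O)c(C)c(=O)c1OC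
F7 | step 5 | (10E)-11-iodo-10-methylundec-10-en-1-ol | OCCCCCCCCC/C(C)=C/I
F8 | step 5 | tributyl[(1E)-11-hydroxy-2-methylundec-1-en-1-yl]stannane | CCCC[Sn](CCCC)(CCCC)/C=C(\C)CCCCCCCCCO
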